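The skeleton is a coumaronochromone (11H-benzofuro[2,3-b]chromen-11-one): ring A = C4a, C5–C8, C8a; ring C = O1, C2, C3, C4; ring B = C1'–C6'; furan ring = C2, C3, C1', C2', O. The target adds dihydropyran rings O5–C6 and O4'–C3', a prenyl group on C8 and OH on C7 and C5'. It has no stereocentre.
The C8 prenyl group comes from an aromatic Claisen rearrangement of the 7-O-(1,1-dimethylallyl) ether. This is placed last so that the hydrogenation in step 9 never meets the prenyl group.
Both dihydropyran rings are cut at their aryl–CH2 bonds (C3'–CH2 in ring B, C6–CH2 in ring A), which leads back to a bis(1,1-dimethylpropargyl) ether. One flask (twofold gold-catalysed 6-endo-dig hydroarylation, then H2 over Pd/C) turns the tetracycle into the hexacycle.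
Enabling feature: the ether oxygen on C4' has only one free ortho carbon, C3', which lies between the oxygen-bearing C2' and C4'. The ether oxygen on C5 has only C6, which lies between C5 and C7. Each is the most nucleophilic CH of its ring, and the hydrogen-free O–C(CH3)2 carbon folds the chain towards it.
The tetracycle comes from the union of a 2-aminochromone (rings A, C) with a 2-alkoxy-1,4-benzoquinone (ring B), whose para carbonyl oxygens become the furan oxygen on C2' and the 5'-OH. Rings form in the order C, furan (as ring B aromatises), then both pyrans together.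

Key step: step 9

Step 1
Reactants: 1 2,4,6-trihydroxyacetophenone
Product: 2 1-[4-(benzyloxy)-2,6-dihydroxyphenyl]ethan-1-one
Conditions: BnBr (1.0 equiv), K2CO3 (1.0 equiv), DMF, 0 °C to rt
Reagents that add atoms: benzyl bromide, BrCc1ccccc1
Why: Williamson ether synthesis, in which the 4-OH is the only hydroxyl not hydrogen-bonded to the acetyl carbonyl and the most acidic one, so one equivalent of base and halide should alkylate it in preference to the two chelated ortho hydroxyls.

Step 2
Reactants: 2 1-[4-(benzyloxy)-2,6-dihydroxyphenyl]ethan-1-one; 3 3-chloro-3-methylbut-1-yne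
Product: 4 1-{4-(benzyloxy)-2-hydroxy-6-[(2-methylbut-3-yn-2-yl)oxy]phenyl}ethan-1-one
Conditions: 3 (1.3 equiv), DBU (1.3 equiv), CuCl2·2H2O (1 mol %), MeCN, 0 °C
Reagents that add atoms: none
Why: Copper-catalysed propargylic O-alkylation (through a copper allenylidene) is the standard entry to aryl 1,1-dimethylpropargyl ethers, the two free hydroxyls are equivalent, and the hydroxyl that remains is locked in a hydrogen bond to the ketone, which should stop a second alkylation.

Step 3
Reactants: 4 1-{4-(benzyloxy)-2-hydroxy-6-[(2-methylbut-3-yn-2-yl)oxy]phenyl}ethan-1-one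
Product: 5 1-{4-(benzyloxy)-2-hydroxy-6-[(2-methylbut-3-yn-2-yl)oxy]phenyl}-3,3-bis(methylsulfanyl)prop-2-en-1-one
Conditions: KOtBu (3 equiv, in portions), CS2, THF, 0 °C; MeI (2 equiv), 0 °C to rt; aq. HCl work-up
Reagents that add atoms: carbon disulfide, S=C=S; iodomethane, CI
Why: Ketene dithioacetal formation, in which the methyl ketone enolate adds to CS2 and the dithiolate is S-methylated twice, while portionwise addition of the base leaves no surplus alkoxide and should keep the less acidic alkyne C–H untouched.

Step 4
Reactants: 5 1-{4-(benzyloxy)-2-hydroxy-6-[(2-methylbut-3-yn-2-yl)oxy]phenyl}-3,3-bis(methylsulfanyl)prop-2-en-1-one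
Product: 7 7-(benzyloxy)-5-[(2-methylbut-3-yn-2-yl)oxy]-2-(pyrrolidin-1-yl)-4H-chromen-4-one, via 2-(methylsulfanyl)chromone 6 (not isolated)
Conditions: pyrrolidine (5 equiv), THF, 65 °C
Reagents that add atoms: pyrrolidine, C1CCNC1
Why: Two vinylic addition–elimination events at the push–pull carbon, the ortho phenoxide first closing ring C with loss of methanethiol and pyrrolidine then replacing the second methylsulfanyl group, which is the usual preparation of 2-aminochromones.

Step 5
Reactants: 8 resorcinol; 3 3-chloro-3-methylbut-1-yne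
Product: 9 3-[(2-methylbut-3-yn-2-yl)oxy]phenol
Conditions: 8 (3 equiv), DBU (1 equiv), CuCl2·2H2O (1 mol %), MeCN, 0 °C
Reagents that add atoms: none
Why: The same copper-catalysed propargylic O-alkylation as in step 2, held at the mono-ether stage by the excess of resorcinol, which is washed out with water.

Step 6
Reactants: 9 3-[(2-methylbut-3-yn-2-yl)oxy]phenol
Product: 10 2-[(2-methylbut-3-yn-2-yl)oxy]cyclohexa-2,5-diene-1,4-dione
Conditions: (KSO3)2NO (2.2 equiv), KH2PO4 buffer, H2O/acetone, 0 °C to rt
Reagents that add atoms: potassium nitrosodisulfonate, [K+].[K+].[O]N(S(=O)(=O)[O-])S(=O)(=O)[O-]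
Why: Teuber oxidation, in which the nitrosodisulfonate radical turns a phenol with a free para position into the para-quinone, and here that position (next to the ether carbon) is open, so the 2-alkoxy-1,4-benzoquinone should result under neutral conditions that spare the alkyne and the tertiary ether.

Step 7
Reactants: 7 7-(benzyloxy)-5-[(2-methylbut-3-yn-2-yl)oxy]-2-(pyrrolidin-1-yl)-4H-chromen-4-one; 10 2-[(2-methylbut-3-yn-2-yl)oxy]cyclohexa-2,5-diene-1,4-dione
Product: 12 7-benzyloxy-5'-hydroxy-5,4'-bis[(2-methylbut-3-yn-2-yl)oxy]coumaronochromone, via hydroquinone adduct 11 (not isolated)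
Conditions: glacial AcOH, N2, rt to 60 °C
Reagents that add atoms: none
Why: Proposed new method: C3 of the 2-aminochromone is the alpha carbon of an enaminone with two donors (N and O1) and should add in Michael fashion to C5 of the quinone, the carbon conjugated to the carbonyl group that the alkoxy group does not deactivate; tautomerisation gives the hydroquinone, whose hydroxyl ortho to the new bond adds to the protonated (iminium) form of C2 in the 5-exo-trig mode and expels pyrrolidine, which closes the furan ring without an oxidant and leaves the other quinone oxygen as the 5'-OH next to the ether; the closest known reaction type is the Nenitzescu-type synthesis of 5-hydroxybenzofurans from enaminones and 1,4-benzoquinones in acetic acid, where the amine is lost in the same way, and the new element is a 2-aminochromone partner whose C2 stands at the carboxyl oxidation level.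

Step 8
Reactants: 12 7-benzyloxy-5'-hydroxy-5,4'-bis[(2-methylbut-3-yn-2-yl)oxy]coumaronochromone
Product: 13 5'-acetoxy-7-benzyloxy-5,4'-bis[(2-methylbut-3-yn-2-yl)oxy]coumaronochromone
Conditions: Ac2O, pyridine, DMAP (cat.), CH2Cl2, rt
Reagents that add atoms: acetic anhydride, CC(=O)OC(C)=O
Why: Simple O-acylation that masks the 5'-OH, which would otherwise add to the neighbouring activated alkyne (6-exo-dig) in the next step, with a group that survives hydrogenation and so keeps the 5'-oxygen distinct from the 7-OH.

Step 9
Reactants: 13 5'-acetoxy-7-benzyloxy-5,4'-bis[(2-methylbut-3-yn-2-yl)oxy]coumaronochromone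
Product: 16 5'-acetoxy-7-hydroxycoumaronochromone fused to two 2,2-dimethyldihydropyran rings (O5–C6 ring; O4'–C3' ring), via ring-A monochromene 14 (not isolated), via bis-chromene 15 (not isolated)
Conditions: Ph3PAuNTf2 (5 mol %), dry toluene, rt to 50 °C; then EtOH, Pd/C (10 wt %), H2 (1 atm), rt
Reagents that add atoms: none
Why: Ph3PAu+ (monovalent gold) binds each terminal alkyne and reverses the polarity of its innately nucleophilic terminal carbon, the adjacent electron-rich arene carbon (C6 in ring A, C3' in ring B) attacks that carbon anti to gold, and rearomatisation with protodeauration releases the 2,2-dimethyl-2H-chromene (14, then 15), after which Pd/C and H2 in the same flask saturate both new C=C bonds and cleave the 7-O-benzyl ether. The closest known reaction type is the gold-catalysed intramolecular hydroarylation (cycloisomerisation) of aryl 1,1-dimethylpropargyl ethers to 2,2-dimethylchromenes, used here twice in one molecule. Both pyran rings close in the 6-endo-dig mode by formation of the aryl–CH bond (C6–CH and C3'–CH), because the three-atom O–C(CH3)2–C tether lets only the terminal alkyne carbon reach the ortho carbon. No stereocentre is formed, and the target has none. Regioselectivity is secured by the substrate, since the second ortho position of each ether oxygen is blocked (C4a in ring A, the acetoxy-bearing C5' in ring B), and attack of oxygen on the alkyne is excluded because the 5'-OH is acetylated. The hydrogenation needs no selectivity, because the prenyl group is not yet present and C2=C3 belongs to the aromatic benzofuran.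

Step 10
Reactants: 17 2-methylbut-3-en-2-ol
Product: 18 tert-butyl 2-methylbut-3-en-2-yl carbonate
Conditions: n-BuLi, THF, −78 to 0 °C; Boc2O; aqueous work-up
Reagents that add atoms: di-tert-butyl dicarbonate, CC(C)(C)OC(=O)OC(=O)OC(C)(C)C
Why: O-acylation of the lithium alkoxide of the tertiary allylic alcohol by the dicarbonate, which gives the mixed carbonate without ionising the allylic C–O bond.

Step 11
Reactants: 16 5'-acetoxy-7-hydroxycoumaronochromone fused to two 2,2-dimethyldihydropyran rings; 18 tert-butyl 2-methylbut-3-en-2-yl carbonate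
Product: 19 5'-acetoxy-7-[(2-methylbut-3-en-2-yl)oxy]coumaronochromone fused to two 2,2-dimethyldihydropyran rings
Conditions: 18 (1.5 equiv), Pd(PPh3)4 (5 mol %), THF, 0 °C
Reagents that add atoms: none
Why: Decarboxylative Tsuji–Trost O-allylation, in which zerovalent palladium ionises the carbonate to a 1,1-dimethyl-π-allyl complex and tert-butoxide, the latter deprotonates the only free phenol (7-OH), and at low temperature the phenoxide should attack the more substituted allyl terminus to give the tertiary ether under neutral conditions that leave the acetate alone.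

Step 12
Reactants: 19 5'-acetoxy-7-[(2-methylbut-3-en-2-yl)oxy]coumaronochromone fused to two 2,2-dimethyldihydropyran rings
Product: 21 target CNP0081329.0 (7,5'-dihydroxy-8-prenylcoumaronochromone fused to the O5–C6 ring plus the O4'–C3' ring), via 8-prenyl acetate 20 (not isolated)
Conditions: toluene, 110 °C; then MeOH, K2CO3 (cat.), rt
Reagents that add atoms: none
Why: Aromatic Claisen rearrangement, whose [3,3] shift can end only on C8 because C6 is alkylated and whose allyl inversion turns the tertiary ether into the linear prenyl group, followed in the same flask by carbonate-catalysed methanolysis of the aryl acetate, which is mild enough for the ortho-prenylphenol and the pyranone.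

Compound list
1 | 2,4,6-trihydroxyacetophenone | CC(=O)c1c(O)cc(O)cc1O | starting material
2 | 1-[4-(benzyloxy)-2,6-dihydroxyphenyl]ethan-1-one | CC(=O)c1c(O)cc(OCc2ccccc2)cc1O | intermediate
3 | 3-chloro-3-methylbut-1-yne | C#CC(C)(C)Cl | starting material
4 | 1-{4-(benzyloxy)-2-hydroxy-6-[(2-methylbut-3-yn-2-yl)oxy]phenyl}ethan-1-one | CC(=O)c1c(O)cc(OCc2ccccc2)cc1OC(C)(C)C#C | intermediate
5 | 1-{4-(benzyloxy)-2-hydroxy-6-[(2-methylbut-3-yn-2-yl)oxy]phenyl}-3,3-bis(methylsulfanyl)prop-2-en-1-one | CSC(SC)=CC(=O)c1c(O)cc(OCc2ccccc2)cc1OC(C)(C)C#C | intermediate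
6 | 7-(benzyloxy)-5-[(2-methylbut-3-yn-2-yl)oxy]-2-(methylsulfanyl)-4H-chromen-4-one | CSc1cc(=O)c2c(OC(C)(C)C#C)cc(OCc3ccccc3)cc2o1 | intermediate
7 | 7-(benzyloxy)-5-[(2-methylbut-3-yn-2-yl)oxy]-2-(pyrrolidin-1-yl)-4H-chromen-4-one | O=c1cc(N2CCCC2)oc2cc(OCc3ccccc3)cc(OC(C)(C)C#C)c12 | intermediate
8 | resorcinol | Oc1cccc(O)c1 | starting material
9 | 3-[(2-methylbut-3-yn-2-yl)oxy]phenol | C#CC(C)(C)Oc1cccc(O)c1 | intermediate
10 | 2-[(2-methylbut-3-yn-2-yl)oxy]cyclohexa-2,5-diene-1,4-dione | C#CC(C)(C)OC1=CC(=O)C=CC1=O | intermediate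
11 | 7-(benzyloxy)-3-{2,5-dihydroxy-4-[(2-methylbut-3-yn-2-yl)oxy]phenyl}-5-[(2-methylbut-3-yn-2-yl)oxy]-2-(pyrrolidin-1-yl)-4H-chromen-4-one | O=c1c(-c2cc(O)c(OC(C)(C)C#C)cc2O)c(N2CCCC2)oc2cc(OCc3ccccc3)cc(OC(C)(C)C#C)c12 | intermediate
12 | 7-benzyloxy-5'-hydroxy-5,4'-bis[(2-methylbut-3-yn-2-yl)oxy]coumaronochromone | O=c1c2c(oc3cc(OCc4ccccc4)cc(OC(C)(C)C#C)c13)oc1cc(OC(C)(C)C#C)c(O)cc12 | intermediate
13 | 5'-acetoxy-7-benzyloxy-5,4'-bis[(2-methylbut-3-yn-2-yl)oxy]coumaronochromone | O=c1c2c(oc3cc(OCc4ccccc4)cc(OC(C)(C)C#C)c13)oc1cc(OC(C)(C)C#C)c(OC(C)=O)cc12 | intermediate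
14 | ring-A monochromene (2,2-dimethyl-2H-pyran closed O5–C6; 4'-propargyl ether still open) | O=c1c2c(oc3cc(OCc4ccccc4)c4c(c13)OC(C)(C)C=C4)oc1cc(OC(C)(C)C#C)c(OC(C)=O)cc12 | intermediate
15 | bis-chromene (2,2-dimethyl-2H-pyran rings O5–C6 and O4'–C3'; 7-OBn; 5'-OAc) | O=c1c2c(oc3cc(OCc4ccccc4)c4c(c13)OC(C)(C)C=C4)oc1c3c(c(OC(C)=O)cc12)OC(C)(C)C=C3 | intermediate
16 | 5'-acetoxy-7-hydroxycoumaronochromone fused to two 2,2-dimethyldihydropyran rings (O5–C6; O4'–C3') | O=c1c2c(oc3cc(O)c4c(c13)OC(C)(C)CC4)oc1c3c(c(OC(C)=O)cc12)OC(C)(C)CC3 | intermediate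
17 | 2-methylbut-3-en-2-ol | C=CC(C)(C)O | starting material
18 | tert-butyl 2-methylbut-3-en-2-yl carbonate | C=CC(C)(C)OC(=O)OC(C)(C)C | intermediate
19 | 7-O-(1,1-dimethylallyl) ether of 16 | O=c1c2c(oc3cc(OC(C)(C)C=C)c4c(c13)OC(C)(C)CC4)oc1c3c(c(OC(C)=O)cc12)OC(C)(C)CC3 | intermediate
20 | 5'-O-acetate of the target (8-prenyl, 7-OH) | O=c1c2c(oc3c(CC=C(C)C)c(O)c4c(c13)OC(C)(C)CC4)oc1c3c(c(OC(C)=O)cc12)OC(C)(C)CC3 | intermediate
21 | CNP0081329.0 | CC(C)=CCc1c(O)c2c(c3c(=O)c4c(oc13)oc1c3c(c(O)cc14)OC(C)(C)CC3)OC(C)(C)CC2 | target

Total step count: 12. Longest linear sequence: 9 steps (1, 2, 3, 4, 7, 8, 9, 11, 12).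

Steps most likely to fail

Step 7 (labelled step). Electron transfer between the hydroquinone adduct and unreacted quinone may consume the quinone. Loss of the amine from C2 may be sluggish, and warm acid may cleave the tertiary ether of the quinone. The fallback sets out from 5 and 10 and comes back at 12. Ketene dithioacetal 5 is combined with 10 under BF3·OEt2 in MeCN at 0 °C. This is the known Lewis-acid-mediated Michael addition and cyclisation of alpha-oxoketene dithioacetals with para-quinones. It should give {4-(benzyloxy)-2-hydroxy-6-[(2-methylbut-3-yn-2-yl)oxy]phenyl}{5-hydroxy-6-[(2-methylbut-3-yn-2-yl)oxy]-2-(methylsulfanyl)-1-benzofuran-3-yl}methanone F1. K2CO3 in DMF at 60 °C then lets the ring-A phenoxide displace the methylsulfanyl group by intramolecular addition–elimination, which closes ring C and gives 12.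

Step 9 (key step). The Lewis-acidic gold cation may ionise the tertiary propargylic C–O bonds, with loss of a C5 chain. Traces of water may hydrate the alkynes, or the reaction may stall after the first ring closure. The fallback sets out from 13 and comes back at 16. Compound 13 is heated without any metal in N,N-diethylaniline at about 190 °C. A twofold aromatic propargyl Claisen rearrangement, 1,5-hydrogen shift and oxa-6π electrocyclisation, the classical pericyclic route to 2,2-dimethylchromenes, forms the same two aryl–carbon bonds. This should give 15, which is now isolated. Hydrogenation over Pd/C in EtOH then gives 16.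

Step 3. Surplus alkoxide may deprotonate the terminal alkyne, and CS2 may capture the acetylide. The phenoxide may be O-methylated, or ring closure may occur too early. The fallback changes the order of events so that no alkyne is present during the strong-base step. It sets out from 2 and comes back at 7. KOtBu, CS2 and MeI convert 2 into 1-[4-(benzyloxy)-2,6-dihydroxyphenyl]-3,3-bis(methylsulfanyl)prop-2-en-1-one F2. Warming with pyrrolidine gives 7-(benzyloxy)-5-hydroxy-2-(pyrrolidin-1-yl)-4H-chromen-4-one F3. The remaining 5-OH is then alkylated with 3 (DBU, CuCl2·2H2O, MeCN) to give 7.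

Further compounds
F1 | step 7 | {4-(benzyloxy)-2-hydroxy-6-[(2-methylbut-3-yn-2-yl)oxy]phenyl}{5-hydroxy-6-[(2-methylbut-3-yn-2-yl)oxy]-2-(methylsulfanyl)-1-benzofuran-3-yl}methanone | CSc1oc2cc(OC(C)(C)C#C)c(O)cc2c1C(=O)c1c(O)cc(OCc2ccccc2)cc1OC(C)(C)C#C
F0 | step 9 | none | none
F2 | step 3 | 1-[4-(benzyloxy)-2,6-dihydroxyphenyl]-3,3-bis(methylsulfanyl)prop-2-en-1-one | CSC(SC)=CC(=O)c1c(O)cc(OCc2ccccc2)cc1O
F3 | step 3 | 7-(benzyloxy)-5-hydroxy-2-(pyrrolidin-1-yl)-4H-chromen-4-one | O=c1cc(N2CCCC2)oc2cc(OCc3ccccc3)cc(O)c12
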